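The diaryl ether oxygen of the target is attached to ring A at C6, next to the carboxyl carbon C1, and to ring B at C1', next to the phenolic C2'. That pattern is read as the ring-opened form of a spiro coumaranone cyclohexa-2,4-dienone. Oxidative dearomatization of ring B in a 2,2'-dihydroxybenzophenone (ring A: 2-OMe, 3-isovaleryl, 6-OH; ring B: 2'-OH, 4'-Me, 6'-CH2OAc) forms the O–C1' bond and the five-membered ring in one operation. Hydroxide then severs the ketone–C1' bond, releasing the hindered benzoic acid and the doubly ortho-substituted diaryl ether with no metal-mediated etherification. The lone stereocentre is set last by asymmetric transfer hydrogenation.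

Key step: step 12

Remark: the carbinol carbon of the target is read as (R) (CIP order OH > aryl > CH2 > H). Every stereocentre formed before step 14 is later oxidised or cleaved, so those compounds are carried as racemates or diastereomer mixtures.

Step 1
Reactants: 1 4-hydroxy-2-methoxybenzaldehyde
Product: 2 2-methoxy-4-(methoxymethoxy)benzaldehyde
Conditions: MOMCl, iPr2NEt, CH2Cl2, 0 °C to rt
Reagents that add atoms: chloromethyl methyl ether, COCCl
Why: Base-mediated O-alkylation of the acidic para-formyl phenol (Williamson-type acetal protection) installs the group that later directs lithiation, and the aldehyde is untouched.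

Step 2
Reactants: 2 2-methoxy-4-(methoxymethoxy)benzaldehyde; 3 isobutylmagnesium bromide
Product: 4 racemic 1-[2-methoxy-4-(methoxymethoxy)phenyl]-3-methylbutan-1-ol
Conditions: THF, −20 to 0 °C; then H2O
Reagents that add atoms: isobutylmagnesium bromide (3), CC(C)C[Mg]Br
Why: Grignard 1,2-addition to the aryl aldehyde builds the five-carbon side chain; the carbinol forms racemic, which is immaterial because it is oxidised in step 10.

Step 3
Reactants: 4 racemic 1-[2-methoxy-4-(methoxymethoxy)phenyl]-3-methylbutan-1-ol
Product: 5 racemic tert-butyl{1-[2-methoxy-4-(methoxymethoxy)phenyl]-3-methylbutoxy}dimethylsilane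
Conditions: TBSCl, imidazole, DMF, rt
Reagents that add atoms: tert-butyldimethylsilyl chloride, CC(C)(C)[Si](C)(C)Cl
Why: Imidazole-promoted silylation caps the secondary alcohol with a group that is inert to alkyllithiums, does not direct metalation, and can later be removed by fluoride without touching acetals or esters.

Step 4
Reactants: 5 racemic tert-butyl{1-[2-methoxy-4-(methoxymethoxy)phenyl]-3-methylbutoxy}dimethylsilane
Product: 7 racemic 3-[1-(tert-butyldimethylsilyloxy)-3-methylbutyl]-2-methoxy-6-(methoxymethoxy)benzaldehyde, via aryllithium 6 (not isolated)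
Conditions: n-BuLi, TMEDA, THF, −10 to 0 °C; DMF, −78 °C to rt; then H2O
Reagents that add atoms: N,N-dimethylformamide, CN(C)C=O
Why: Directed ortho-metalation: the ring hydrogen between OMe and OMOM is the most acidic and is chelated by both oxygens, so lithiation should occur there, and formylation of the aryllithium with DMF gives the aldehyde after hydrolysis of the hemiaminal.

Step 5
Reactants: 8 3-hydroxy-5-methylbenzoic acid
Product: 9 3-(hydroxymethyl)-5-methylphenol
Conditions: BH3·THF, THF, 0 °C to rt; then H2O
Reagents that add atoms: none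
Why: Chemoselective borane reduction of a carboxylic acid through its acyloxyborane; the aryl borate formed at the phenol is hydrolysed on work-up.

Step 6
Reactants: 9 3-(hydroxymethyl)-5-methylphenol
Product: 10 [3-(methoxymethoxy)-5-methylphenyl]methanol
Conditions: MOMCl (1.05 equiv), K2CO3, acetone, rt
Reagents that add atoms: chloromethyl methyl ether, COCCl
Why: Under carbonate only the phenol is ionised, so Williamson-type O-alkylation should cap the phenol and leave the benzylic alcohol free to act as the second directing group.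

Step 7
Reactants: 10 [3-(methoxymethoxy)-5-methylphenyl]methanol; 7 racemic 3-[1-(tert-butyldimethylsilyloxy)-3-methylbutyl]-2-methoxy-6-(methoxymethoxy)benzaldehyde
Product: 12 [2-(hydroxymethyl)-6-(methoxymethoxy)-4-methylphenyl]{3-[1-(tert-butyldimethylsilyloxy)-3-methylbutyl]-2-methoxy-6-(methoxymethoxy)phenyl}methanol (racemic diastereomer mixture), via dilithio species 11 (not isolated)
Conditions: 10, n-BuLi (2 equiv per 10), TMEDA, Et2O, 0 °C to rt; then 7, THF, −78 to 0 °C; then H2O
Reagents that add atoms: none
Why: Cooperative directed ortho-metalation by the lithium benzyloxide and the OMOM group places lithium on the carbon between them, and 1,2-addition of this aryllithium to the non-enolisable aldehyde joins the rings; the new carbinol centre is uncontrolled and is erased in step 10.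

Step 8
Reactants: 12 [2-(hydroxymethyl)-6-(methoxymethoxy)-4-methylphenyl]{3-[1-(tert-butyldimethylsilyloxy)-3-methylbutyl]-2-methoxy-6-(methoxymethoxy)phenyl}methanol
Product: 13 2-[{3-[1-(tert-butyldimethylsilyloxy)-3-methylbutyl]-2-methoxy-6-(methoxymethoxy)phenyl}(hydroxy)methyl]-3-(methoxymethoxy)-5-methylbenzyl acetate (racemic diastereomer mixture)
Conditions: Ac2O (1.2 equiv), pyridine, DMAP (cat.), CH2Cl2, 0 °C
Reagents that add atoms: acetic anhydride, CC(=O)OC(C)=O
Why: DMAP-catalysed acylation should select the unhindered primary benzylic hydroxyl, because the diaryl carbinol is buried between four ortho substituents and the other secondary oxygen is silylated.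

Step 9
Reactants: 13 2-[{3-[1-(tert-butyldimethylsilyloxy)-3-methylbutyl]-2-methoxy-6-(methoxymethoxy)phenyl}(hydroxy)methyl]-3-(methoxymethoxy)-5-methylbenzyl acetate
Product: 14 2-{hydroxy[3-(1-hydroxy-3-methylbutyl)-2-methoxy-6-(methoxymethoxy)phenyl]methyl}-3-(methoxymethoxy)-5-methylbenzyl acetate (racemic diastereomer mixture)
Conditions: HF·pyridine, pyridine, THF, 0 °C to rt
Reagents that add atoms: none
Why: Fluoride-driven Si–O cleavage in a pyridine-buffered medium should free the secondary alcohol without acyl migration, acetal loss or ionisation of the benzhydrol.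

Step 10
Reactants: 14 2-{hydroxy[3-(1-hydroxy-3-methylbutyl)-2-methoxy-6-(methoxymethoxy)phenyl]methyl}-3-(methoxymethoxy)-5-methylbenzyl acetate
Product: 15 2-[2-methoxy-6-(methoxymethoxy)-3-(3-methylbutanoyl)benzoyl]-3-(methoxymethoxy)-5-methylbenzyl acetate
Conditions: Dess–Martin periodinane (3 equiv), CH2Cl2, rt
Reagents that add atoms: none
Why: Dess–Martin oxidation should convert both secondary carbinols into ketones in one operation, the phenols being masked as acetals and the primary oxygen as acetate so that neither a quinone nor a phthalide can form.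

Step 11
Reactants: 15 2-[2-methoxy-6-(methoxymethoxy)-3-(3-methylbutanoyl)benzoyl]-3-(methoxymethoxy)-5-methylbenzyl acetate
Product: 16 3-hydroxy-2-[6-hydroxy-2-methoxy-3-(3-methylbutanoyl)benzoyl]-5-methylbenzyl acetate
Conditions: TFA, CH2Cl2, 0 °C to rt; aqueous work-up
Reagents that add atoms: none
Why: Acid-catalysed acetal cleavage removes both aryl MOM ethers, each assisted by the hydrogen bond the freed phenol makes to the diaryl ketone, while the acetate is inert to anhydrous acid.

Step 12
Reactants: 16 3-hydroxy-2-[6-hydroxy-2-methoxy-3-(3-methylbutanoyl)benzoyl]-5-methylbenzyl acetate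
Product: 18 racemic [4-methoxy-4'-methyl-5-(3-methylbutanoyl)-2',3-dioxo-3H-spiro[1-benzofuran-2,1'-cyclohexa[3,5]dien]-6'-yl]methyl acetate, via aryloxyiodane 17 (not isolated)
Conditions: PhI(OAc)2 (1.1 equiv), (CF3)2CHOH, 0 °C to rt, high dilution
Reagents that add atoms: none
Why: The ring B phenol is the more electron-rich of the two, because ring A carries carbonyl groups both ortho (C1) and para (C3) to its hydroxyl; it exchanges an acetate on trivalent iodine to give aryloxyiodane 17, and the ring A oxygen, held over C1' by the diaryl ketone, attacks that carbon as iodobenzene departs. The closest known reaction type is the oxidative phenol coupling of hydroxybenzophenones to grisadienones, run here as a hypervalent-iodine dearomatizing spiroetherification. The new ring is the five-membered coumaranone, closed in the 5-exo-trig mode onto the C1'=C2' bond of ring B. The spiro carbon C1' is the only new stereocentre; nothing controls it, it forms as a racemate and is destroyed in step 13. The step needs chemoselectivity (oxidation of ring B, not ring A) and site selectivity (attack at C1', not at the free C3' and C5' positions); the first is secured by the two acyl groups on ring A, the second by the five-ring geometry of the internal nucleophile and by the non-nucleophilic, cation-stabilising solvent.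

Step 13
Reactants: 18 racemic [4-methoxy-4'-methyl-5-(3-methylbutanoyl)-2',3-dioxo-3H-spiro[1-benzofuran-2,1'-cyclohexa[3,5]dien]-6'-yl]methyl acetate
Product: 20 6-[2-hydroxy-6-(hydroxymethyl)-4-methylphenoxy]-2-methoxy-3-(3-methylbutanoyl)benzoic acid, via acetoxymethyl diaryl ether acid 19 (not isolated)
Conditions: LiOH (5 equiv), THF/H2O, 0 °C to rt; then 1 M HCl to pH 3
Reagents that add atoms: lithium hydroxide (aqueous), [Li+].[OH-]
Why: Hydroxide adds to the strained, non-enolisable coumaranone carbonyl and the C3–C1' bond breaks in a retro-Claisen fragmentation driven by rearomatisation of ring B to its phenoxide, after which ordinary saponification removes the acetate; any lactone formed by internal opening would be hydrolysed to the same acid.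

Step 14
Reactants: 20 6-[2-hydroxy-6-(hydroxymethyl)-4-methylphenoxy]-2-methoxy-3-(3-methylbutanoyl)benzoic acid
Product: 21 6-[2-hydroxy-6-(hydroxymethyl)-4-methylphenoxy]-3-[(1R)-1-hydroxy-3-methylbutyl]-2-methoxybenzoic acid
Conditions: RuCl(p-cymene)[(R,R)-TsDPEN] (2 mol %), HCO2H/Et3N (5:2), DMF, 40 °C
Reagents that add atoms: none
Why: Noyori–Ikariya asymmetric transfer hydrogenation: the ruthenium hydride with the (R,R)-ligand delivers hydride to the Si face of the aryl alkyl ketone (aryl held over the η6-arene by a CH–π contact), which by analogy with simple aryl alkyl ketones should give the (R)-carbinol, and formate is an irreversible hydrogen source compatible with the carboxylate, phenol and benzylic alcohol.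

Compound list
1 | 4-hydroxy-2-methoxybenzaldehyde | COc1cc(O)ccc1C=O | starting material
2 | 2-methoxy-4-(methoxymethoxy)benzaldehyde | COCOc1ccc(C=O)c(OC)c1 | intermediate
3 | isobutylmagnesium bromide | CC(C)C[Mg]Br | starting material
4 | racemic 1-[2-methoxy-4-(methoxymethoxy)phenyl]-3-methylbutan-1-ol | COCOc1ccc(C(O)CC(C)C)c(OC)c1 | intermediate
5 | racemic tert-butyl{1-[2-methoxy-4-(methoxymethoxy)phenyl]-3-methylbutoxy}dimethylsilane | COCOc1ccc(C(O[Si](C)(C)C(C)(C)C)CC(C)C)c(OC)c1 | intermediate
6 | aryllithium of 5, lithium on the ring carbon between OMe and OMOM (not isolated) | COCOc1ccc(C(O[Si](C)(C)C(C)(C)C)CC(C)C)c(OC)c1[Li] | intermediate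
7 | racemic 3-[1-(tert-butyldimethylsilyloxy)-3-methylbutyl]-2-methoxy-6-(methoxymethoxy)benzaldehyde | COCOc1ccc(C(O[Si](C)(C)C(C)(C)C)CC(C)C)c(OC)c1C=O | intermediate
8 | 3-hydroxy-5-methylbenzoic acid | Cc1cc(O)cc(C(=O)O)c1 | starting material
9 | 3-(hydroxymethyl)-5-methylphenol | Cc1cc(O)cc(CO)c1 | intermediate
10 | [3-(methoxymethoxy)-5-methylphenyl]methanol | COCOc1cc(C)cc(CO)c1 | intermediate
11 | lithium [2-lithio-3-(methoxymethoxy)-5-methylphenyl]methanolate (not isolated) | [Li]OCc1cc(C)cc(OCOC)c1[Li] | intermediate
12 | [2-(hydroxymethyl)-6-(methoxymethoxy)-4-methylphenyl]{3-[1-(tert-butyldimethylsilyloxy)-3-methylbutyl]-2-methoxy-6-(methoxymethoxy)phenyl}methanol, racemic diastereomer mixture | OCc1cc(C)cc(OCOC)c1C(O)c1c(OC)c(C(O[Si](C)(C)C(C)(C)C)CC(C)C)ccc1OCOC | intermediate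
13 | 2-[{3-[1-(tert-butyldimethylsilyloxy)-3-methylbutyl]-2-methoxy-6-(methoxymethoxy)phenyl}(hydroxy)methyl]-3-(methoxymethoxy)-5-methylbenzyl acetate, racemic diastereomer mixture | CC(=O)OCc1cc(C)cc(OCOC)c1C(O)c1c(OC)c(C(O[Si](C)(C)C(C)(C)C)CC(C)C)ccc1OCOC | intermediate
14 | 2-{hydroxy[3-(1-hydroxy-3-methylbutyl)-2-methoxy-6-(methoxymethoxy)phenyl]methyl}-3-(methoxymethoxy)-5-methylbenzyl acetate, racemic diastereomer mixture | CC(=O)OCc1cc(C)cc(OCOC)c1C(O)c1c(OC)c(C(O)CC(C)C)ccc1OCOC | intermediate
15 | 2-[2-methoxy-6-(methoxymethoxy)-3-(3-methylbutanoyl)benzoyl]-3-(methoxymethoxy)-5-methylbenzyl acetate | CC(=O)OCc1cc(C)cc(OCOC)c1C(=O)c1c(OC)c(C(=O)CC(C)C)ccc1OCOC | intermediate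
16 | 3-hydroxy-2-[6-hydroxy-2-methoxy-3-(3-methylbutanoyl)benzoyl]-5-methylbenzyl acetate | COc1c(C(=O)CC(C)C)ccc(O)c1C(=O)c1c(O)cc(C)cc1COC(C)=O | intermediate
17 | acetoxy(phenyl)iodanyl ether of the ring B phenol of 16, trivalent iodine (not isolated) | COc1c(C(=O)CC(C)C)ccc(O)c1C(=O)c1c(OI(OC(C)=O)c2ccccc2)cc(C)cc1COC(C)=O | intermediate
18 | racemic [4-methoxy-4'-methyl-5-(3-methylbutanoyl)-2',3-dioxo-3H-spiro[1-benzofuran-2,1'-cyclohexa[3,5]dien]-6'-yl]methyl acetate | COc1c(C(=O)CC(C)C)ccc2OC3(C(=O)c12)C(=O)C=C(C)C=C3COC(C)=O | intermediate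
19 | 6-[2-(acetoxymethyl)-6-hydroxy-4-methylphenoxy]-2-methoxy-3-(3-methylbutanoyl)benzoic acid (not isolated) | COc1c(C(=O)CC(C)C)ccc(Oc2c(O)cc(C)cc2COC(C)=O)c1C(=O)O | intermediate
20 | 6-[2-hydroxy-6-(hydroxymethyl)-4-methylphenoxy]-2-methoxy-3-(3-methylbutanoyl)benzoic acid | COc1c(C(=O)CC(C)C)ccc(Oc2c(O)cc(C)cc2CO)c1C(=O)O | intermediate
21 | 6-[2-hydroxy-6-(hydroxymethyl)-4-methylphenoxy]-3-[(1R)-1-hydroxy-3-methylbutyl]-2-methoxybenzoic acid | COc1c([C@H](O)CC(C)C)ccc(Oc2c(O)cc(C)cc2CO)c1C(=O)O | target

Total step count: 14 (ring A arm steps 1–4, ring B arm steps 5–6, union and endgame steps 7–14).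
Longest linear sequence: 12 steps (steps 1–4, then 7–14).

Steps most likely to fail

1. Step 12. The oxidant may engage the ring A phenol and close the isomeric spirocycle. Oxidised ring B may instead be captured at its unsubstituted C3' or C5' positions by acetate or by a second molecule, or be over-oxidised. The fallback gives up the dearomatization and makes the C6–O–C1' bond by nucleophilic aromatic substitution. It sets out from 10 and 3 and returns at 20. Dilithio species 11, made from 10 as in step 7, would be quenched with B(OMe)3 and oxidised with H2O2/NaOH to 2-(hydroxymethyl)-6-(methoxymethoxy)-4-methylphenol F1. Commercial 4-fluoro-2-methoxybenzaldehyde F2 and 3 would give racemic 1-(4-fluoro-2-methoxyphenyl)-3-methylbutan-1-ol F3. Treatment with n-BuLi (2.2 equiv, THF, −78 °C) should lithiate the alkoxide between F and OMe, and DMF would then give 6-fluoro-3-(1-hydroxy-3-methylbutyl)-2-methoxybenzaldehyde F4. Dess–Martin oxidation would give 6-fluoro-2-methoxy-3-(3-methylbutanoyl)benzaldehyde F5, whose fluorine is activated by an ortho formyl and a para acyl group. F1 and F5 with K2CO3 in DMF should give 6-[2-(hydroxymethyl)-6-(methoxymethoxy)-4-methylphenoxy]-2-methoxy-3-(3-methylbutanoyl)benzaldehyde F6. Pinnick oxidation (NaClO2, NaH2PO4, 2-methyl-2-butene) would give 6-[2-(hydroxymethyl)-6-(methoxymethoxy)-4-methylphenoxy]-2-methoxy-3-(3-methylbutanoyl)benzoic acid F7. TFA in CH2Cl2 then removes the acetal to give 20, and step 14 follows.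

2. Step 13. Hydroxide may add in conjugate fashion to the dienone or open the six-membered ring at the dienone carbonyl, or the dienone may dimerise by cycloaddition before the wanted C–C cleavage. The fallback separates rearomatisation from hydrolysis. It sets out from 18 and returns at 20. Heating 18 in toluene should induce the known thermal grisadienedione-to-depsidone isomerisation, in which the acyl group moves from C1' to the C2' oxygen. The product is the aromatic depsidone F8: a dibenzo[b,e][1,4]dioxepin-11-one whose ring A carboxyl is esterified by the C2' oxygen of ring B, with 2-OMe and 3-isovaleryl on ring A and 4'-Me and 6'-CH2OAc on ring B. Saponification of this aryl ester lactone and of the acetate with LiOH in THF/H2O, followed by acidification, gives 20.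

3. Step 7. Dilithiation of 10 may be incomplete, or the aggregated dianion may add too slowly to the doubly ortho-substituted aldehyde, so that proton transfer consumes the aryllithium. The fallback reverses the polarity of the union and uses an electrophile already at the ketone oxidation level. It sets out from 5 and 10 and returns at 15. Dilithio species 11 would be carboxylated with CO2 and acidified mildly to lactonise to 7-(methoxymethoxy)-5-methyl-2-benzofuran-1(3H)-one F9. Aryllithium 6, made from 5 as in step 4 but not formylated, would open F9 at −78 °C to [2-(hydroxymethyl)-6-(methoxymethoxy)-4-methylphenyl]{3-[1-(tert-butyldimethylsilyloxy)-3-methylbutyl]-2-methoxy-6-(methoxymethoxy)phenyl}methanone F10. Acetylation (Ac2O, pyridine, DMAP) would give 2-{3-[1-(tert-butyldimethylsilyloxy)-3-methylbutyl]-2-methoxy-6-(methoxymethoxy)benzoyl}-3-(methoxymethoxy)-5-methylbenzyl acetate F11. HF·pyridine would give 2-[3-(1-hydroxy-3-methylbutyl)-2-methoxy-6-(methoxymethoxy)benzoyl]-3-(methoxymethoxy)-5-methylbenzyl acetate F12, and Dess–Martin oxidation of its single carbinol gives 15.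

Further compounds
F1 | step 12 | 2-(hydroxymethyl)-6-(methoxymethoxy)-4-methylphenol | COCOc1cc(C)cc(CO)c1O
F2 | step 12 | 4-fluoro-2-methoxybenzaldehyde | COc1cc(F)ccc1C=O
F3 | step 12 | racemic 1-(4-fluoro-2-methoxyphenyl)-3-methylbutan-1-ol | COc1cc(F)ccc1C(O)CC(C)C
F4 | step 12 | racemic 6-fluoro-3-(1-hydroxy-3-methylbutyl)-2-methoxybenzaldehyde | COc1c(C(O)CC(C)C)ccc(F)c1C=O
F5 | step 12 | 6-fluoro-2-methoxy-3-(3-methylbutanoyl)benzaldehyde | COc1c(C(=O)CC(C)C)ccc(F)c1C=O
F6 | step 12 | 6-[2-(hydroxymethyl)-6-(methoxymethoxy)-4-methylphenoxy]-2-methoxy-3-(3-methylbutanoyl)benzaldehyde | COc1c(C(=O)CC(C)C)ccc(Oc2c(OCOC)cc(C)cc2CO)c1C=O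
F7 | step 12 | 6-[2-(hydroxymethyl)-6-(methoxymethoxy)-4-methylphenoxy]-2-methoxy-3-(3-methylbutanoyl)benzoic acid | COc1c(C(=O)CC(C)C)ccc(Oc2c(OCOC)cc(C)cc2CO)c1C(=O)O
F8 | step 13 | depsidone isomer of 18 (ring A carboxyl esterified by the C2' oxygen of ring B; CH2OAc retained) | COc1c(C(=O)CC(C)C)ccc2Oc3c(COC(C)=O)cc(C)cc3OC(=O)c12
F9 | step 7 | 7-(methoxymethoxy)-5-methyl-2-benzofuran-1(3H)-one | COCOc1cc(C)cc2COC(=O)c12
F10 | step 7 | racemic [2-(hydroxymethyl)-6-(methoxymethoxy)-4-methylphenyl]{3-[1-(tert-butyldimethylsilyloxy)-3-methylbutyl]-2-methoxy-6-(methoxymethoxy)phenyl}methanone | OCc1cc(C)cc(OCOC)c1C(=O)c1c(OC)c(C(O[Si](C)(C)C(C)(C)C)CC(C)C)ccc1OCOC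
F11 | step 7 | racemic 2-{3-[1-(tert-butyldimethylsilyloxy)-3-methylbutyl]-2-methoxy-6-(methoxymethoxy)benzoyl}-3-(methoxymethoxy)-5-methylbenzyl acetate | CC(=O)OCc1cc(C)cc(OCOC)c1C(=O)c1c(OC)c(C(O[Si](C)(C)C(C)(C)C)CC(C)C)ccc1OCOC
F12 | step 7 | racemic 2-[3-(1-hydroxy-3-methylbutyl)-2-methoxy-6-(methoxymethoxy)benzoyl]-3-(methoxymethoxy)-5-methylbenzyl acetate | CC(=O)OCc1cc(C)cc(OCOC)c1C(=O)c1c(OC)c(C(O)CC(C)C)ccc1OCOC
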